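**Plan**
1. Numbering (germacrane): C1 ketone carbon, C2 =CH, C3 furanone C–O, C4 CH bearing C15H2OH, C5 CH2, C6 CH–O, C7 ring-fusion CH, C8 CH–OAng, C9 CH2, C10 C(C14H3)–O, C11 =C, C12 lactone C=O, C13 =CH2.
2. Cuts, late to early: the C15–O silyl ether, the C12 carbonyl (allylic C–H oxidation of a 3-methylenetetrahydrofuran), the C8 angelate, then the C7–C11 bond of the five-membered oxygen ring.
3. Feature used: C7 lies between the two oxygen-bearing carbons C6 and C8. A C7–C8 epoxide whose C6 oxygen carries C12–C11–C13 as a propargyl group gives, by one-electron opening of the C7–O bond, a C7 radical that closes on C11 (5-exo-dig) and leaves the C8 hydroxyl and the C11=C13 methylene.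
4. Earlier cuts: C7=C8 (ring-closing metathesis), O–C3 (gold-catalysed furanone closure of a hydroxy ynone), C1–C2 (acetylide plus Weinreb amide); this gives an alkyne fragment (C2–C7, C15) and an amide fragment (C1, C8–C10, C14).
5. Forward ring order: furanone, then the ten-membered carbocycle, then the tetrahydrofuran (key step), which is oxidized to the lactone.
6. Stereochemistry: C10 from (R)-lactic acid (dioxolanone alkylation); C6 from lactone 1 after Mitsunobu inversion; C4 by trans aldol of that lactone; C8 by face-selective epoxidation of the Z ring alkene; C7 in the radical ring closure (trans fusion).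

Key step: step 16

Remark: the SMILES is read as (4S,6R,7S,8R,10S) with a trans-fused lactone (H6/H7 anti) and an angelate, (Z)-2-methylbut-2-enoate; the numbering of line 1 is used for all later compounds.

**Alkyne fragment**

Step 1
Reactants: 1 (S)-5-(hydroxymethyl)dihydrofuran-2(3H)-one
Product: 3 (S)-5-vinyldihydrofuran-2(3H)-one, via (S)-5-oxotetrahydrofuran-2-carbaldehyde 2 (not isolated)
Conditions: (COCl)2, DMSO, CH2Cl2, −78 °C; Et3N; then excess Ph3P=CH2 (from Ph3PCH3Br, KN(SiMe3)2, THF), −78 → 0 °C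
Reagents that add atoms: methyltriphenylphosphonium bromide, C[P+](c1ccccc1)(c1ccccc1)c1ccccc1.[Br-]
Why: Swern oxidation to the labile α-acyloxy aldehyde and Wittig methylenation in the same flask, so the aldehyde is never handled; neither bond change touches the C6 stereocentre.

Step 2
Reactants: 3 (S)-5-vinyldihydrofuran-2(3H)-one
Product: 4 (3S,5S)-3-(hydroxymethyl)-5-vinyldihydrofuran-2(3H)-one
Conditions: LiN(iPr)2, THF, −78 °C; CH2O gas (cracked paraformaldehyde), −78 → −40 °C; NH4Cl (aq)
Reagents that add atoms: formaldehyde, C=O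
Why: aldol reaction of the lactone lithium enolate with formaldehyde, in which the electrophile should enter anti to the C5 vinyl group and give the trans-3,5 lactone, which sets C4.

Step 3
Reactants: 4 (3S,5S)-3-(hydroxymethyl)-5-vinyldihydrofuran-2(3H)-one
Product: 5 (3S,5S)-3-{[tert-butyl(diphenyl)silyl]oxymethyl}-5-vinyldihydrofuran-2(3H)-one
Conditions: tBuPh2SiCl, imidazole, DMF, rt
Reagents that add atoms: tert-butyl(chloro)diphenylsilane, CC(C)(C)[Si](Cl)(c1ccccc1)c1ccccc1
Why: imidazole-mediated silylation of the primary alcohol gives a robust ether that masks the C15 hydroxyl until the last step.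

Step 4
Reactants: 5 (3S,5S)-3-{[tert-butyl(diphenyl)silyl]oxymethyl}-5-vinyldihydrofuran-2(3H)-one
Product: 6 (3S,5S)-3-{[tert-butyl(diphenyl)silyl]oxymethyl}-5-vinyltetrahydrofuran-2-ol (lactol, both anomers)
Conditions: iBu2AlH, CH2Cl2, −78 °C; Rochelle salt (aq)
Reagents that add atoms: none
Why: partial reduction of the lactone stops at the aluminium hemiacetal at low temperature and gives the lactol on work-up, with C4 and C6 untouched.

Step 5
Reactants: 6 (3S,5S)-3-{[tert-butyl(diphenyl)silyl]oxymethyl}-5-vinyltetrahydrofuran-2-ol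
Product: 7 (3S,5R)-5-{[tert-butyl(diphenyl)silyl]oxymethyl}hept-1-en-6-yn-3-ol
Conditions: dimethyl (1-diazo-2-oxopropyl)phosphonate, K2CO3, MeOH, 0 °C → rt
Reagents that add atoms: dimethyl (1-diazo-2-oxopropyl)phosphonate, COP(=O)(OC)C(=[N+]=[N-])C(C)=O
Why: Seyferth–Gilbert homologation with the Ohira–Bestmann reagent on the open hydroxy-aldehyde form of the lactol turns the aldehyde carbon into C3 of a terminal alkyne and frees the C6 hydroxyl; the descriptor at C4 changes to R by priority only.

Step 6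
Reactants: 7 (3S,5R)-5-{[tert-butyl(diphenyl)silyl]oxymethyl}hept-1-en-6-yn-3-ol
Product: 8 tert-butyl{[(2R,4R)-2-ethynyl-4-(4-methoxyphenoxy)hex-5-en-1-yl]oxy}diphenylsilane
Conditions: 4-MeOC6H4OH, PPh3, iPrO2CN=NCO2iPr, THF, 0 °C → rt
Reagents that add atoms: 4-methoxyphenol, COc1ccc(O)cc1
Why: Mitsunobu etherification, in which SN2 displacement of the oxyphosphonium by the phenoxide inverts C6 to R and masks the oxygen as an oxidatively removable aryl ether.

**Amide fragment**

Step 7
Reactants: 9 (R)-lactic acid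
Product: 10 (2R,5R)-2-tert-butyl-5-methyl-1,3-dioxolan-4-one
Conditions: tBuCHO, TsOH·H2O (cat.), pentane, reflux (water separator); crystallization at low temperature
Reagents that add atoms: pivalaldehyde, CC(C)(C)C=O
Why: acid-catalysed acetalization of the α-hydroxy acid (Seebach dioxolanone) should give mainly the cis isomer, whose acetal carbon stores the chirality of the lactate carbon.

Step 8
Reactants: 10 (2R,5R)-2-tert-butyl-5-methyl-1,3-dioxolan-4-one
Product: 11 (2R,5S)-5-allyl-2-tert-butyl-5-methyl-1,3-dioxolan-4-one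
Conditions: LiN(iPr)2, THF, −78 °C; allyl bromide, −78 → −30 °C
Reagents that add atoms: allyl bromide, C=CCBr
Why: alkylation of the dioxolanone lithium enolate anti to the tert-butyl group (self-regeneration of the stereocentre) puts allyl in the place of the former hydrogen and makes C10 quaternary.

Step 9
Reactants: 11 (2R,5S)-5-allyl-2-tert-butyl-5-methyl-1,3-dioxolan-4-one
Product: 12 (S)-2-hydroxy-N-methoxy-N,2-dimethylpent-4-enamide
Conditions: MeNH(OMe)·HCl, iPrMgCl, THF, −20 → 0 °C; NH4Cl (aq)
Reagents that add atoms: N,O-dimethylhydroxylamine hydrochloride, CNOC.Cl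
Why: Weinreb amide formation by attack of the chloromagnesium amide on the acylal carbonyl; collapse of the hemiacetal releases pivalaldehyde and the tertiary alkoxide without touching the quaternary centre.

**Union and endgame**

Step 10
Reactants: 8 tert-butyl{[(2R,4R)-2-ethynyl-4-(4-methoxyphenoxy)hex-5-en-1-yl]oxy}diphenylsilane; 12 (S)-2-hydroxy-N-methoxy-N,2-dimethylpent-4-enamide
Product: 13 (4S,8R,10R)-8-{[tert-butyl(diphenyl)silyl]oxymethyl}-4-hydroxy-10-(4-methoxyphenoxy)-4-methyldodeca-1,11-dien-6-yn-5-one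
Conditions: 8, n-BuLi, THF, −78 °C; added to 12 pre-treated with iPrMgCl (1 equiv, THF, −20 °C); −78 → 0 °C; NH4Cl (aq)
Reagents that add atoms: none
Why: Weinreb ketone synthesis, in which the lithium acetylide adds once to the magnesium alkoxide–amide chelate and the ynone is released only on work-up, which keeps the base-sensitive propargylic C4 centre safe.

Step 11
Reactants: 13 (4S,8R,10R)-8-{[tert-butyl(diphenyl)silyl]oxymethyl}-4-hydroxy-10-(4-methoxyphenoxy)-4-methyldodeca-1,11-dien-6-yn-5-one
Product: 14 (S)-2-allyl-5-[(2S,4R)-1-{[tert-butyl(diphenyl)silyl]oxy}-4-(4-methoxyphenoxy)hex-5-en-2-yl]-2-methylfuran-3(2H)-one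
Conditions: (Ph3P)AuCl (5 mol %), AgOSO2CF3 (5 mol %), toluene, rt
Reagents that add atoms: none
Why: gold-catalysed 5-endo-dig hydroalkoxylation of the ynone by the tertiary hydroxyl followed by protodeauration, the known route from hydroxy ynones to 3(2H)-furanones; no stereocentre is touched.

Step 12
Reactants: 14 (S)-2-allyl-5-[(2S,4R)-1-{[tert-butyl(diphenyl)silyl]oxy}-4-(4-methoxyphenoxy)hex-5-en-2-yl]-2-methylfuran-3(2H)-one
Product: 15 (2S,4R,5Z,8S)-2-{[tert-butyl(diphenyl)silyl]oxymethyl}-4-(4-methoxyphenoxy)-8-methyl-11-oxabicyclo[6.2.1]undeca-1(10),5-dien-9-one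
Conditions: second-generation Hoveyda–Grubbs catalyst (10 mol %), 1,4-benzoquinone (20 mol %), toluene (0.001 M), 80 °C
Reagents that add atoms: none
Why: ring-closing metathesis of the two monosubstituted alkenes, held close by the 2,5-disubstituted furanone, closes C7=C8; the oxygen-bridged medium ring should accept only the Z alkene, and benzoquinone suppresses allyl isomerization.

Step 13
Reactants: 15 (2S,4R,5Z,8S)-2-{[tert-butyl(diphenyl)silyl]oxymethyl}-4-(4-methoxyphenoxy)-8-methyl-11-oxabicyclo[6.2.1]undeca-1(10),5-dien-9-one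
Product: 16 (2S,4R,5Z,8S)-2-{[tert-butyl(diphenyl)silyl]oxymethyl}-4-hydroxy-8-methyl-11-oxabicyclo[6.2.1]undeca-1(10),5-dien-9-one
Conditions: (NH4)2Ce(NO3)6, MeCN/H2O (4:1), 0 °C
Reagents that add atoms: none
Why: oxidative dearylation of the 4-methoxyphenyl ether by tetravalent cerium (arene oxidation, attack of water at the ipso carbon) frees the C6 allylic alcohol with retention, since the C6–O bond is not broken.

Step 14
Reactants: 16 (2S,4R,5Z,8S)-2-{[tert-butyl(diphenyl)silyl]oxymethyl}-4-hydroxy-8-methyl-11-oxabicyclo[6.2.1]undeca-1(10),5-dien-9-one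
Product: 17 (2S,4R,5Z,8S)-2-{[tert-butyl(diphenyl)silyl]oxymethyl}-8-methyl-4-(prop-2-yn-1-yloxy)-11-oxabicyclo[6.2.1]undeca-1(10),5-dien-9-one
Conditions: HC≡CCH2OC(=NH)CCl3, CF3SO3H (10 mol %), CH2Cl2, 0 °C → rt
Reagents that add atoms: prop-2-yn-1-yl 2,2,2-trichloroacetimidate, C#CCOC(=N)C(Cl)(Cl)Cl
Why: acid-catalysed O-alkylation with a trichloroacetimidate installs the tether C12–C11–C13 without base, so the epimerizable C4–H next to the furanone is not put at risk.

Step 15
Reactants: 17 (2S,4R,5Z,8S)-2-{[tert-butyl(diphenyl)silyl]oxymethyl}-8-methyl-4-(prop-2-yn-1-yloxy)-11-oxabicyclo[6.2.1]undeca-1(10),5-dien-9-one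
Product: 18 (2S,4R,8S)-2-{[tert-butyl(diphenyl)silyl]oxymethyl}-cis-5,6-epoxy-8-methyl-4-(prop-2-yn-1-yloxy)-11-oxabicyclo[6.2.1]undec-1(10)-en-9-one, epoxide oxygen on the ring face opposite to the C4 ether oxygen (germacrane C8 R)
Conditions: mCPBA, NaHCO3, CH2Cl2, 0 °C
Reagents that add atoms: 3-chloroperoxybenzoic acid, OOC(=O)c1cccc(Cl)c1
Why: Prilezhaev epoxidation of the only electron-rich alkene; with C6–H eclipsing the Z alkene (allylic 1,3-strain) the ring carbon C5 covers one face, so the peracid should attack the open face that carries the C6 oxygen, which gives the cis-epoxide ring-trans to that oxygen and fixes C8 as R.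

Step 16
Reactants: 18 (2S,4R,8S)-2-{[tert-butyl(diphenyl)silyl]oxymethyl}-cis-5,6-epoxy-8-methyl-4-(prop-2-yn-1-yloxy)-11-oxabicyclo[6.2.1]undec-1(10)-en-9-one
Product: 19 (4S,6R,7R,8R,10S) tricyclic alcohol: the furanone-bridged ten-membered ring with a 3-methylenetetrahydrofuran (O–C12H2–C11(=C13H2)) trans-fused at C6–C7, free 8-OH and 15-O-silyl ether
Conditions: (C5H5)2TiCl2, Zn dust, THF, rt [gives (C5H5)2TiCl]; added slowly to 18, THF, rt; then 1 M HCl (aq)
Reagents that add atoms: none
Why: (C5H5)2TiCl gives one electron to the epoxide (Nugent–RajanBabu opening), and homolysis of the C7–O bond, favoured over C8–O by chelation of titanium between the epoxide and the C6 ether oxygen, turns the electrophilic epoxide carbon C7 into a nucleophilic β-titanoxy radical. This radical adds to the inner alkyne carbon C11, and the vinyl radical at C13 is reduced by a second (C5H5)2TiCl and protonated on work-up, or takes hydrogen from THF. The closest known reaction type is the trivalent-titanium cyclization of epoxy propargyl ethers to 3-methylenetetrahydrofurans, used as precursors of α-methylene-γ-butyrolactones. The tetrahydrofuran ring closes in the 5-exo-dig mode. C8 keeps its epoxide C–O bond and so its R configuration, while C7 is set in the ring closure: with C6–H in the radical plane the tether on the C6 oxygen reaches only the face anti to C5, which gives the trans fusion (H6/H7 anti) whatever the configuration of C7 in the epoxide. The step needs ring closure to outrun reduction of the C7 radical (which would lead to loss of the C6 alkoxide) and the furanone to stay untouched; slow addition keeps (C5H5)2TiCl low, closure of an oxygen-tethered hexynyl radical is fast, and the vinylogous ester is not reduced by this mild reductant.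

Step 17
Reactants: 19 tricyclic alcohol (8-OH)
Product: 20 (4S,6R,7S,8R,10S) 8-O-angelate of 19
Conditions: angelic acid, 2,4,6-Cl3C6H2COCl, Et3N, toluene, rt; then 19, 80 °C
Reagents that add atoms: angelic acid, C/C=C(/C)C(=O)O
Why: Yamaguchi-type acylation through the mixed 2,4,6-trichlorobenzoic anhydride without DMAP, the established way to make hindered angelates without Z-to-E isomerization; C8 is acylated with retention.

Step 18
Reactants: 20 8-O-angelate of 19
Product: 21 (4S,6R,7S,8R,10S) 15-O-[tert-butyl(diphenyl)silyl] ether of the target (α-methylene-γ-butyrolactone)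
Conditions: CrO3, pyridine, CH2Cl2, rt
Reagents that add atoms: chromium trioxide, O=[Cr](=O)=O
Why: allylic oxidation with CrO3·2 pyridine at the doubly activated C12 methylene (next to the ring oxygen and allylic to the exocyclic alkene), the standard conversion of 3-methylenetetrahydrofurans into α-methylene-γ-butyrolactones.

Step 19
Reactants: 21 15-O-silyl ether of the target
Product: 22 target, 8-angeloyloxy-15-hydroxy-1-oxo-3,10-epoxygermacra-2,11(13)-dien-6,12-olide (4S,6R,7S,8R,10S)
Conditions: HF·pyridine, pyridine, THF, 0 °C → rt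
Reagents that add atoms: none
Why: fluoride cleavage of the primary silyl ether under buffered, weakly acidic conditions that should leave the α-methylene lactone, the angelate and the furanone intact.

**Compound list**
1 | (S)-5-(hydroxymethyl)dihydrofuran-2(3H)-one | OC[C@@H]1CCC(=O)O1 | starting material
2 | (S)-5-oxotetrahydrofuran-2-carbaldehyde | O=C[C@@H]1CCC(=O)O1 | intermediate (not isolated)
3 | (S)-5-vinyldihydrofuran-2(3H)-one | C=C[C@@H]1CCC(=O)O1 | intermediate
4 | (3S,5S)-3-(hydroxymethyl)-5-vinyldihydrofuran-2(3H)-one | C=C[C@@H]1C[C@@H](CO)C(=O)O1 | intermediate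
5 | (3S,5S)-3-{[tert-butyl(diphenyl)silyl]oxymethyl}-5-vinyldihydrofuran-2(3H)-one | C=C[C@@H]1C[C@@H](CO[Si](c2ccccc2)(c2ccccc2)C(C)(C)C)C(=O)O1 | intermediate
6 | (3S,5S)-3-{[tert-butyl(diphenyl)silyl]oxymethyl}-5-vinyltetrahydrofuran-2-ol | C=C[C@@H]1C[C@@H](CO[Si](c2ccccc2)(c2ccccc2)C(C)(C)C)C(O)O1 | intermediate
7 | (3S,5R)-5-{[tert-butyl(diphenyl)silyl]oxymethyl}hept-1-en-6-yn-3-ol | C=C[C@@H](O)C[C@@H](CO[Si](c1ccccc1)(c1ccccc1)C(C)(C)C)C#C | intermediate
8 | tert-butyl{[(2R,4R)-2-ethynyl-4-(4-methoxyphenoxy)hex-5-en-1-yl]oxy}diphenylsilane | C=C[C@H](Oc1ccc(OC)cc1)C[C@@H](CO[Si](c1ccccc1)(c1ccccc1)C(C)(C)C)C#C | intermediate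
9 | (R)-lactic acid | C[C@@H](O)C(=O)O | starting material
10 | (2R,5R)-2-tert-butyl-5-methyl-1,3-dioxolan-4-one | C[C@H]1O[C@@H](C(C)(C)C)OC1=O | intermediate
11 | (2R,5S)-5-allyl-2-tert-butyl-5-methyl-1,3-dioxolan-4-one | C=CC[C@]1(C)O[C@@H](C(C)(C)C)OC1=O | intermediate
12 | (S)-2-hydroxy-N-methoxy-N,2-dimethylpent-4-enamide | C=CC[C@](C)(O)C(=O)N(C)OC | intermediate
13 | (4S,8R,10R)-8-{[tert-butyl(diphenyl)silyl]oxymethyl}-4-hydroxy-10-(4-methoxyphenoxy)-4-methyldodeca-1,11-dien-6-yn-5-one | C=CC[C@](C)(O)C(=O)C#C[C@H](CO[Si](c1ccccc1)(c1ccccc1)C(C)(C)C)C[C@@H](Oc1ccc(OC)cc1)C=C | intermediate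
14 | (S)-2-allyl-5-[(2S,4R)-1-{[tert-butyl(diphenyl)silyl]oxy}-4-(4-methoxyphenoxy)hex-5-en-2-yl]-2-methylfuran-3(2H)-one | C=CC[C@]1(C)OC(=CC1=O)[C@H](CO[Si](c2ccccc2)(c2ccccc2)C(C)(C)C)C[C@@H](Oc2ccc(OC)cc2)C=C | intermediate
15 | (2S,4R,5Z,8S)-2-{[tert-butyl(diphenyl)silyl]oxymethyl}-4-(4-methoxyphenoxy)-8-methyl-11-oxabicyclo[6.2.1]undeca-1(10),5-dien-9-one | C[C@]12C/C=C\[C@H](Oc3ccc(OC)cc3)C[C@@H](CO[Si](c3ccccc3)(c3ccccc3)C(C)(C)C)C(=CC1=O)O2 | intermediate
16 | (2S,4R,5Z,8S)-2-{[tert-butyl(diphenyl)silyl]oxymethyl}-4-hydroxy-8-methyl-11-oxabicyclo[6.2.1]undeca-1(10),5-dien-9-one | C[C@]12C/C=C\[C@H](O)C[C@@H](CO[Si](c3ccccc3)(c3ccccc3)C(C)(C)C)C(=CC1=O)O2 | intermediate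
17 | (2S,4R,5Z,8S)-2-{[tert-butyl(diphenyl)silyl]oxymethyl}-8-methyl-4-(prop-2-yn-1-yloxy)-11-oxabicyclo[6.2.1]undeca-1(10),5-dien-9-one | C[C@]12C/C=C\[C@H](OCC#C)C[C@@H](CO[Si](c3ccccc3)(c3ccccc3)C(C)(C)C)C(=CC1=O)O2 | intermediate
18 | cis-5,6-epoxide of 17, oxygen ring-trans to the C4 ether oxygen | C[C@]12C[C@H]3O[C@H]3[C@H](OCC#C)C[C@@H](CO[Si](c4ccccc4)(c4ccccc4)C(C)(C)C)C(=CC1=O)O2 | intermediate
19 | (4S,6R,7R,8R,10S) tricyclic alcohol with trans-fused 3-methylenetetrahydrofuran, 8-OH, 15-O-silyl ether | C=C1CO[C@@H]2C[C@@H](CO[Si](c4ccccc4)(c4ccccc4)C(C)(C)C)C3=CC(=O)[C@](C)(C[C@@H](O)[C@@H]12)O3 | intermediate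
20 | (4S,6R,7S,8R,10S) 8-O-angelate of 19 | C=C1CO[C@@H]2C[C@@H](CO[Si](c4ccccc4)(c4ccccc4)C(C)(C)C)C3=CC(=O)[C@](C)(C[C@@H](OC(=O)/C(C)=C\C)[C@@H]12)O3 | intermediate
21 | (4S,6R,7S,8R,10S) 15-O-[tert-butyl(diphenyl)silyl] ether of the target | C=C1C(=O)O[C@@H]2C[C@@H](CO[Si](c4ccccc4)(c4ccccc4)C(C)(C)C)C3=CC(=O)[C@](C)(C[C@@H](OC(=O)/C(C)=C\C)[C@@H]12)O3 | intermediate
22 | target, (4S,6R,7S,8R,10S)-8-angeloyloxy-15-hydroxy-1-oxo-3,10-epoxygermacra-2,11(13)-dien-6,12-olide | C=C1C(=O)O[C@@H]2C[C@@H](CO)C3=CC(=O)[C@](C)(C[C@@H](OC(=O)/C(C)=C\C)[C@@H]12)O3 | target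

**Totals**
Total step count: 19. Longest linear sequence: 16 steps (steps 1–6 and 10–19).

**Steps most likely to fail**

Step 16. The epoxide may open at the C8–O bond instead of the C7–O bond. The C7 radical may also be reduced by a second titanium before it closes, with loss of the C6 alkoxide, or the epoxide may simply be deoxygenated. The fallback sets out from 17 and comes back at 20, and makes the C7 radical from a C–O bond that leaves no choice of site. Dihydroxylation of 17 (OsO4 cat., N-methylmorpholine N-oxide, acetone/H2O) on the same open face should give the 7,8-cis-diol of 17 F1. The less hindered C8 hydroxyl is acylated with the mixed anhydride of step 17 to the 8-angelate 7-alcohol F2. PhOC(S)Cl and pyridine then give the 7-O-phenoxythiocarbonyl 8-angelate F3. Bu3SnH with Et3B and air at ambient temperature (Barton–McCombie generation of the C7 radical, then the same 5-exo-dig closure; the low temperature limits angelate isomerization) should give 20.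

Step 12. Ring closure may lose to oligomerization or to allyl isomerization because the bridged ten-membered ring is strained. The fallback sets out from 14 and comes back at 15. OsO4/NaIO4 with 2,6-lutidine cleaves both terminal alkenes to the dialdehyde from 14 F4. Intramolecular McMurry coupling (TiCl3, Zn–Cu couple, DME, reflux, high dilution) then closes C7=C8 to give 15; the aryloxy-bearing C6 next to the aldehyde must be watched for epimerization.

Step 15. Facial selectivity in the epoxidation of the ether 17 may be poor, which would scramble C8. The fallback sets out from 16 and comes back at 18, and uses the free hydroxyl as a directing group. mCPBA on the allylic alcohol 16 delivers oxygen under hydrogen-bond control to the face that carries the C6 hydroxyl in the allylic-strain-minimized conformer, the mode known for medium-ring Z-cycloalkenols, and should give the epoxy alcohol from 16 F5. O-Propargylation under neutral conditions (Ag2O, propargyl bromide, CH2Cl2) then gives 18.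

**Further compounds**
F1 | step 16 | 7,8-cis-diol of 17, both hydroxyls ring-trans to the C6 oxygen | C[C@]12C[C@@H](O)[C@@H](O)[C@H](OCC#C)C[C@@H](CO[Si](c3ccccc3)(c3ccccc3)C(C)(C)C)C(=CC1=O)O2
F2 | step 16 | 8-angelate 7-alcohol | C[C@]12C[C@@H](OC(=O)/C(C)=C\C)[C@@H](O)[C@H](OCC#C)C[C@@H](CO[Si](c3ccccc3)(c3ccccc3)C(C)(C)C)C(=CC1=O)O2
F3 | step 16 | 7-O-phenoxythiocarbonyl 8-angelate | C[C@]12C[C@@H](OC(=O)/C(C)=C\C)[C@@H](OC(=S)Oc3ccccc3)[C@H](OCC#C)C[C@@H](CO[Si](c3ccccc3)(c3ccccc3)C(C)(C)C)C(=CC1=O)O2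
F4 | step 12 | dialdehyde from 14 (C7 and C8 as CHO) | O=CC[C@]1(C)OC(=CC1=O)[C@H](CO[Si](c2ccccc2)(c2ccccc2)C(C)(C)C)C[C@@H](Oc2ccc(OC)cc2)C=O
F5 | step 15 | epoxy alcohol from 16 (cis-epoxide ring-trans to the C6 hydroxyl) | C[C@]12C[C@H]3O[C@H]3[C@H](O)C[C@@H](CO[Si](c4ccccc4)(c4ccccc4)C(C)(C)C)C(=CC1=O)O2
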